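**Plan**
1. Cuts: first the biaryl bond between the C5 positions of the two pendant guaiacyl rings, giving tetralin chloride 15 and oxolane bromide 32. Then C4–C4a and C2–C3 of tetralin ring B together, giving aryl iodide/enolate 13 and the three-carbon piece 4. In the oxolane, the exocyclic CH2OH carbon (Wittig, then hydroboration) and the C3–C4 ring bond (as a metathesis alkene).
2. Enabling feature: C4H2–C3(OH)–CH2OH of ring B is the carbon skeleton of lactic acid. C4 hangs on arene carbon C4a of ring A, ortho to the benzhydrylic C1. C2 bears CH2OH, so it is the α-carbon of an aldehyde. An aryl radical at C4a, a lactic-acid-derived methylene-dioxolanone and an aldehyde enolate at C2 can therefore be joined in one radical relay.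
3. Forward, tetralin: C1 is made first (two aryl groups on one carbon), ring A is iodinated at C4a, and ring B is closed in one step. Hydride then removes the acetal helper.
4. Forward, oxolane: allylic ether, ring-closing metathesis, dihydroxylation, ketone, methylene, hydroboration. The halves are then joined by borylation/Suzuki–Miyaura coupling and debenzylated.
5. Stereochemistry, tetralin: C1 from a rhodium/chiral-diene conjugate addition; C3 from (R)-lactic acid through its acetal carbon; C2 from C1.
6. Stereochemistry, oxolane: the aryl-bearing carbon from a Sharpless kinetic resolution. The other two centres form because OsO4 and 9-BBN both add to the face opposite to the aryl group.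

Key step: step 8

Numbering in the text: tetralin C1 (pendant aryl), C2 (CH2OH), C3 (carbinol), C4 (CH2), C4a/C8a (fusion carbons of ring A). Oxolane O1, C2 (aryl), C3 (CH2OH), C4 (carbinol), C5.
Assumption 1: the oxolane half is built exactly as the SMILES reads, with aryl (C2), CH2OH (C3) and benzyl (C4) all on one ring face (2,3-cis) and the hydroxyl on the other.
Assumption 2: the sense of induction of the chiral diene in step 5 is taken from the closest β-aryl enals; should it prove opposite, the enantiomeric ligand is used.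

**Dioxolanone piece (steps 1–2)**

Step 1
Reactants: 1 (R)-lactic acid
Product: 2 (2R,5R)-2-tert-butyl-5-methyl-1,3-dioxolan-4-one
Conditions: t-BuCHO, p-TsOH (cat.), pentane, reflux, Dean–Stark; crystallisation from pentane, −78 °C
Reagents that add atoms: pivalaldehyde CC(C)(C)C=O
Why: Acid-catalysed acetalisation of an α-hydroxy acid, in which the lactic acid stereocentre steers the new acetal carbon to the cis isomer, which crystallisation frees from the minor trans isomer.

Step 2
Reactants: 2 (2R,5R)-2-tert-butyl-5-methyl-1,3-dioxolan-4-one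
Product: 4 (2R)-2-tert-butyl-5-methylidene-1,3-dioxolan-4-one, via bromide 3 (not isolated)
Conditions: NBS, AIBN (cat.), cyclohexane, reflux; filter; then Et3N, Et2O, 0 °C → rt
Reagents that add atoms: N-bromosuccinimide O=C1CCC(=O)N1Br (bromine of 3 only)
Why: Wohl–Ziegler-type radical bromination of the captodative C5–H followed by E2 loss of HBr toward the methyl group; the lactic acid centre is given up while the acetal carbon keeps the chirality (self-regeneration of stereocentres).

**Tetralin half (steps 3–9)**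

Step 3
Reactants: 5 5-chlorovanillin
Product: 6 4-(benzyloxy)-3-chloro-5-methoxybenzaldehyde
Conditions: BnBr, K2CO3, DMF, 60 °C
Reagents that add atoms: benzyl bromide BrCc1ccccc1
Why: Williamson ether synthesis on the acidic phenol; the chlorine is kept as the later coupling handle because it is inert to tin radicals.

Step 4
Reactants: 6 4-(benzyloxy)-3-chloro-5-methoxybenzaldehyde; 7 (triphenylphosphoranylidene)acetaldehyde
Product: 8 (2E)-3-[4-(benzyloxy)-3-chloro-5-methoxyphenyl]prop-2-enal
Conditions: PhMe, 80 °C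
Reagents that add atoms: none
Why: Wittig reaction of a stabilised ylide, which should give the E enal and brings in C2 and the CH2OH carbon on C2.

Step 5
Reactants: 8 (2E)-3-[4-(benzyloxy)-3-chloro-5-methoxyphenyl]prop-2-enal; 9 [3-(benzyloxy)-4-methoxyphenyl]boronic acid
Product: 10 (3R)-3-[4-(benzyloxy)-3-chloro-5-methoxyphenyl]-3-[3-(benzyloxy)-4-methoxyphenyl]propanal
Conditions: [RhCl(C2H4)2]2 (1.5 mol %), (S,S)-Ph-bod* [(1S,4S)-2,5-diphenylbicyclo[2.2.2]octa-2,5-diene, 3.3 mol %], KOH (0.5 equiv), MeOH–H2O 10:1, 30 °C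
Reagents that add atoms: none
Why: Rhodium/chiral-diene-catalysed asymmetric 1,4-addition of an arylboronic acid to a β-aryl enal; ligand-controlled face selection in the arylrhodation sets C1.

Step 6
Reactants: 10 (3R)-diarylpropanal
Product: 11 (3S)-3-[4-(benzyloxy)-3-chloro-5-methoxyphenyl]-3-[5-(benzyloxy)-2-iodo-4-methoxyphenyl]propanal
Conditions: NIS, CF3CO2H (cat.), MeCN, 0 °C → rt, dark
Reagents that add atoms: N-iodosuccinimide O=C1CCC(=O)N1I
Why: Electrophilic aromatic iodination, expected para to the benzyloxy group of the dialkoxy ring (the future C4a) because chlorine deactivates the other ring; C1 is untouched and only its descriptor changes.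

Step 7
Reactants: 11 (3S)-iodo aldehyde
Product: 12 (1E,3S)-3-[4-(benzyloxy)-3-chloro-5-methoxyphenyl]-3-[5-(benzyloxy)-2-iodo-4-methoxyphenyl]prop-1-en-1-yl acetate
Conditions: Ac2O, Et3N, DMAP (cat.), THF, 60 °C
Reagents that add atoms: acetic anhydride CC(=O)OC(C)=O
Why: Enol acetate formation by O-acylation of the aldehyde enolate; an E/Z mixture is harmless because the alkene geometry is lost in step 8 (E isomer drawn).

Step 8
Reactants: 12 enol acetate; 4 (2R)-2-tert-butyl-5-methylidene-1,3-dioxolan-4-one
Product: 14 spiro-dioxolanone aldehyde (tetralin C1 S, C2 R, C3 S; acetal carbon R), via tributyltin enolate 13 (not isolated)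
Conditions: Bu3SnOMe (1.0 equiv), PhH, 60 °C, MeOAc distilled off; then 4 (5 equiv), AIBN (0.2 equiv, in portions), PhH (0.1 M), 80 °C
Reagents that add atoms: tributyltin methoxide CCCC[Sn](CCCC)(CCCC)OC (tin of 13 only)
Why: Proposed new method: a tin-radical chain in which Bu3Sn• takes iodine from C4a of 13 (the C–Cl bond is inert), the σ-aryl radical adds to the free CH2 terminus of 4 (bond C4–C4a), the captodative radical thus placed on C3 attacks C2, the nucleophilic carbon of the stannyl enolate (bond C2–C3), and the α-stannyloxy radical expels Bu3Sn• by β-scission, which releases the aldehyde of 14 and carries the chain, so that no hydrogen donor is present to intercept an intermediate radical. The closest known reaction types are Giese-type additions of carbon radicals to 2-tert-butyl-5-methylidene-1,3-dioxolan-4-one with trapping anti to the tert-butyl group, and the radical alkylation of tributyltin enolates by α-carbonyl radicals to give 1,4-dicarbonyl compounds; what is new is their union in one [4+2] annulation started by an aryl radical. Ring B closes in the 6-exo-trig mode, since 7-endo attack at the oxygen-bearing carbon is disfavoured by ring size and would forfeit the α-oxygen stabilisation. C3 is set by the acetal carbon of 4, whose tert-butyl group shields one face of the planar dioxolanonyl radical so that C2 bonds anti to it; C2 is set by C1 through a chair-like transition state with the pendant aryl group and the enolate side chain pseudo-equatorial (trans), which is also the thermodynamically preferred position of the epimerisable CHO. The step needs polarity-ordered chemoselectivity, secured because each radical meets its matched partner: the aryl radical meets the excess acceptor 4, the electrophilic C3 radical meets the electron-rich enolate held six atoms away (expected to be faster than addition to a second 4 or 1,5-hydrogen transfer from C1–H), and the tin radical meets the weak C–I bond.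

Step 9
Reactants: 14 spiro-dioxolanone aldehyde
Product: 15 (2S,3S,4S)-6-(benzyloxy)-4-[4-(benzyloxy)-3-chloro-5-methoxyphenyl]-2,3-bis(hydroxymethyl)-7-methoxy-1,2,3,4-tetrahydronaphthalen-2-ol
Conditions: LiAlH4, THF, 0 °C → rt; H2O, aq NaOH work-up
Reagents that add atoms: none
Why: Hydride reduction of the aldehyde and of the dioxolanone carbonyl, whose hemiacetal then collapses, removes the acetal helper and gives both CH2OH groups and the tertiary alcohol without touching a stereocentre.

**Oxolane half (steps 10–19)**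

Step 10
Reactants: 16 5-bromovanillin
Product: 17 4-(benzyloxy)-3-bromo-5-methoxybenzaldehyde
Conditions: BnBr, K2CO3, DMF, 60 °C
Reagents that add atoms: benzyl bromide BrCc1ccccc1
Why: Williamson ether synthesis; the phenol stays masked to the end so that no quinone methide can scramble the benzylic ether carbon.

Step 11
Reactants: 17 4-(benzyloxy)-3-bromo-5-methoxybenzaldehyde; 18 vinylmagnesium bromide
Product: 19 rac-1-[4-(benzyloxy)-3-bromo-5-methoxyphenyl]prop-2-en-1-ol
Conditions: THF, −78 → 0 °C; aq NH4Cl
Reagents that add atoms: none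
Why: Grignard 1,2-addition to the aldehyde, faster at low temperature than any halogen–metal exchange at the aryl bromide; the carbinol forms as the racemate.

Step 12
Reactants: 19 rac-allylic alcohol
Product: 20 (1R)-1-[4-(benzyloxy)-3-bromo-5-methoxyphenyl]prop-2-en-1-ol
Conditions: Ti(OiPr)4 (0.2 equiv), D-(−)-diisopropyl tartrate (0.24 equiv), t-BuOOH (0.6 equiv), 4 Å MS, CH2Cl2, −20 °C
Reagents that add atoms: none
Why: Sharpless kinetic resolution; with the D-(−)-tartrate the S alcohol should be epoxidised faster, which leaves the R alcohol that becomes oxolane C2.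

Step 13
Reactants: 21 1-(benzyloxy)-4-bromo-2-methoxybenzene; 22 3-chloro-2-(chloromethyl)prop-1-ene
Product: 24 1-(benzyloxy)-4-[2-(chloromethyl)prop-2-en-1-yl]-2-methoxybenzene, via arylmagnesium bromide 23 (not isolated)
Conditions: Mg, THF, reflux; then 22 (3 equiv), Li2CuCl4 (3 mol %), THF, −20 °C → rt
Reagents that add atoms: magnesium [Mg] (in 23 only)
Why: Copper-catalysed allylic substitution of a Grignard reagent; the excess of the symmetrical dichloride holds the reaction at monosubstitution, and SN2 and SN2' give the same product.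

Step 14
Reactants: 20 (1R)-allylic alcohol; 24 allylic chloride
Product: 25 (1R)-1-[4-(benzyloxy)-3-bromo-5-methoxyphenyl]prop-2-en-1-yl 2-{[4-(benzyloxy)-3-methoxyphenyl]methyl}prop-2-en-1-yl ether
Conditions: NaH, Bu4NI (cat.), THF–DMF, 0 °C → rt
Reagents that add atoms: none
Why: Williamson ether synthesis at the oxygen of 20, so the carbinol configuration is retained.

Step 15
Reactants: 25 diene ether
Product: 26 (2R)-2-[4-(benzyloxy)-3-bromo-5-methoxyphenyl]-4-{[4-(benzyloxy)-3-methoxyphenyl]methyl}-2,5-dihydrofuran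
Conditions: second-generation Grubbs catalyst RuCl2(=CHPh)(PCy3)(SIMes) (3 mol %), CH2Cl2 (0.01 M), 40 °C
Reagents that add atoms: none
Why: Ring-closing metathesis of a vinyl and a 1,1-disubstituted alkene to a five-membered trisubstituted alkene, driven by loss of ethene.

Step 16
Reactants: 26 2,5-dihydrofuran
Product: 27 (2S,3S,4R)-2-[4-(benzyloxy)-3-bromo-5-methoxyphenyl]-4-{[4-(benzyloxy)-3-methoxyphenyl]methyl}oxolane-3,4-diol
Conditions: OsO4 (2 mol %), NMO, acetone–H2O, 0 °C → rt
Reagents that add atoms: N-methylmorpholine N-oxide C[N+]1([O-])CCOCC1; water O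
Why: Upjohn dihydroxylation; suprafacial osmylation on the ring face opposite to the C2 aryl group puts both hydroxyls trans to it and turns the benzyl group of the new tertiary carbinol cis to it.

Step 17
Reactants: 27 diol
Product: 28 (2S,4R)-2-[4-(benzyloxy)-3-bromo-5-methoxyphenyl]-4-{[4-(benzyloxy)-3-methoxyphenyl]methyl}-4-hydroxyoxolan-3-one
Conditions: IBX, DMSO, rt
Reagents that add atoms: none
Why: IBX oxidation of the secondary alcohol of a 1,2-diol to the α-hydroxy ketone, a base-free method that neither cleaves the glycol nor enolises toward C2.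

Step 18
Reactants: 28 α-hydroxy ketone; 29 methyltriphenylphosphonium bromide
Product: 30 (3S,5S)-5-[4-(benzyloxy)-3-bromo-5-methoxyphenyl]-3-{[4-(benzyloxy)-3-methoxyphenyl]methyl}-4-methylideneoxolan-3-ol
Conditions: 29 (3 equiv), KOt-Bu, THF, 0 °C; then 28, 0 °C → rt
Reagents that add atoms: none
Why: Wittig methylenation with excess non-stabilised ylide (one equivalent is held as the alkoxide) brings in the CH2OH carbon as an sp2 centre, so that its ring carbon receives hydrogen last.

Step 19
Reactants: 30 methylidene oxolanol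
Product: 32 (3S,4R,5R)-5-[4-(benzyloxy)-3-bromo-5-methoxyphenyl]-3-{[4-(benzyloxy)-3-methoxyphenyl]methyl}-4-(hydroxymethyl)oxolan-3-ol, via B-alkyl-9-BBN adduct 31 (not isolated)
Conditions: 9-BBN (3 equiv), THF, rt → 50 °C; then NaOH, H2O2, 0 °C
Reagents that add atoms: 9-borabicyclo[3.3.1]nonane B1C2CCCC1CCC2 (boron of 31 only); hydrogen peroxide OO
Why: Hydroboration–oxidation; boron goes to the terminal carbon and hydrogen enters the ring carbon from the face that carries only the hydroxyl group (opposite to aryl and benzyl), which turns CH2OH onto the crowded face and completes the all-cis array.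

**Coupling and deprotection (steps 20–21)**

Step 20
Reactants: 32 oxolane bromide; 15 tetralin chloride
Product: 34 tetra-O-benzyl ether of the target, via pinacol boronate 33 (not isolated)
Conditions: 32, B2pin2 (1.05 equiv), Pd2(dba)3 (2 mol %), XPhos (8 mol %), KOAc, dioxane, 90 °C; then 15, aq K3PO4, 100 °C
Reagents that add atoms: bis(pinacolato)diboron CC1(C)OB(OC1(C)C)B1OC(C)(C)C(C)(C)O1 (boron of 33 only)
Why: One-pot Miyaura borylation and Suzuki–Miyaura coupling with a bulky biarylphosphine able to activate the hindered aryl chloride; free alcohols are tolerated, and the biaryl axis, with one oxygen ortho substituent per ring, is not a stereogenic element.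

Step 21
Reactants: 34 tetra-O-benzyl ether
Product: 35 target CNP0344108.1
Conditions: H2 (1 atm), Pd/C (10 wt %), EtOAc–MeOH, rt, stopped at full debenzylation
Reagents that add atoms: none
Why: Neutral catalytic hydrogenolysis of four aryl benzyl ethers, which are cleaved faster than the cyclic benzylic ether, so that neither acid nor base can epimerise oxolane C2 or trigger Friedel–Crafts ring closure.

**Compound list**
1 | (R)-lactic acid | C[C@@H](O)C(=O)O | starting material
2 | (2R,5R)-2-tert-butyl-5-methyl-1,3-dioxolan-4-one (cis) | C[C@H]1O[C@@H](C(C)(C)C)OC1=O | intermediate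
3 | (2S,5S)-5-bromo-2-tert-butyl-5-methyl-1,3-dioxolan-4-one (Br trans to tert-butyl) | C[C@@]1(Br)O[C@@H](C(C)(C)C)OC1=O | intermediate
4 | (2R)-2-tert-butyl-5-methylidene-1,3-dioxolan-4-one | C=C1O[C@@H](C(C)(C)C)OC1=O | intermediate
5 | 5-chlorovanillin | COc1cc(C=O)cc(Cl)c1O | starting material
6 | 4-(benzyloxy)-3-chloro-5-methoxybenzaldehyde | COc1cc(C=O)cc(Cl)c1OCc1ccccc1 | intermediate
7 | (triphenylphosphoranylidene)acetaldehyde | O=CC=P(c1ccccc1)(c1ccccc1)c1ccccc1 | starting material
8 | (2E)-3-[4-(benzyloxy)-3-chloro-5-methoxyphenyl]prop-2-enal | COc1cc(/C=C/C=O)cc(Cl)c1OCc1ccccc1 | intermediate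
9 | [3-(benzyloxy)-4-methoxyphenyl]boronic acid | COc1ccc(B(O)O)cc1OCc1ccccc1 | starting material
10 | (3R)-3-[4-(benzyloxy)-3-chloro-5-methoxyphenyl]-3-[3-(benzyloxy)-4-methoxyphenyl]propanal | COc1cc(cc(Cl)c1OCc1ccccc1)[C@H](CC=O)c1ccc(OC)c(OCc2ccccc2)c1 | intermediate
11 | (3S)-3-[4-(benzyloxy)-3-chloro-5-methoxyphenyl]-3-[5-(benzyloxy)-2-iodo-4-methoxyphenyl]propanal | COc1cc(cc(Cl)c1OCc1ccccc1)[C@H](CC=O)c1cc(OCc2ccccc2)c(OC)cc1I | intermediate
12 | (1E,3S)-enol acetate of 11 | COc1cc(cc(Cl)c1OCc1ccccc1)[C@H](/C=C/OC(C)=O)c1cc(OCc2ccccc2)c(OC)cc1I | intermediate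
13 | (1E,3S)-O-tributylstannyl enolate of 11 | COc1cc(cc(Cl)c1OCc1ccccc1)[C@H](/C=C/O[Sn](CCCC)(CCCC)CCCC)c1cc(OCc2ccccc2)c(OC)cc1I | intermediate
14 | tetralin-2-carbaldehyde spiro-fused at C3 to C5 of a (2R)-2-tert-butyl-1,3-dioxolan-4-one (C1 S, C2 R, C3 S; C2 trans to tert-butyl) | COc1cc(cc(Cl)c1OCc1ccccc1)[C@H]1c2cc(OCc3ccccc3)c(OC)cc2C[C@@](O4)(C(=O)O[C@@H]4C(C)(C)C)[C@@H]1C=O | intermediate
15 | (2S,3S,4S)-6-(benzyloxy)-4-[4-(benzyloxy)-3-chloro-5-methoxyphenyl]-2,3-bis(hydroxymethyl)-7-methoxy-1,2,3,4-tetrahydronaphthalen-2-ol | COc1cc(cc(Cl)c1OCc1ccccc1)[C@H]1c2cc(OCc3ccccc3)c(OC)cc2C[C@@](O)(CO)[C@@H]1CO | intermediate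
16 | 5-bromovanillin | COc1cc(C=O)cc(Br)c1O | starting material
17 | 4-(benzyloxy)-3-bromo-5-methoxybenzaldehyde | COc1cc(C=O)cc(Br)c1OCc1ccccc1 | intermediate
18 | vinylmagnesium bromide | C=C[Mg]Br | starting material
19 | rac-1-[4-(benzyloxy)-3-bromo-5-methoxyphenyl]prop-2-en-1-ol | COc1cc(C(O)C=C)cc(Br)c1OCc1ccccc1 | intermediate
20 | (1R)-1-[4-(benzyloxy)-3-bromo-5-methoxyphenyl]prop-2-en-1-ol | COc1cc(cc(Br)c1OCc1ccccc1)[C@H](O)C=C | intermediate
21 | 1-(benzyloxy)-4-bromo-2-methoxybenzene | COc1cc(Br)ccc1OCc1ccccc1 | starting material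
22 | 3-chloro-2-(chloromethyl)prop-1-ene | C=C(CCl)CCl | starting material
23 | [4-(benzyloxy)-3-methoxyphenyl]magnesium bromide | COc1cc([Mg]Br)ccc1OCc1ccccc1 | intermediate
24 | 1-(benzyloxy)-4-[2-(chloromethyl)prop-2-en-1-yl]-2-methoxybenzene | C=C(CCl)Cc1ccc(OCc2ccccc2)c(OC)c1 | intermediate
25 | (R)-bis-allylic ether (diene) | C=C[C@@H](OCC(=C)Cc1ccc(OCc2ccccc2)c(OC)c1)c1cc(OC)c(OCc2ccccc2)c(Br)c1 | intermediate
26 | (2R)-2-aryl-4-(arylmethyl)-2,5-dihydrofuran | COc1cc(CC2=C[C@H](c3cc(OC)c(OCc4ccccc4)c(Br)c3)OC2)ccc1OCc1ccccc1 | intermediate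
27 | (2S,3S,4R)-2-aryl-4-(arylmethyl)oxolane-3,4-diol (both OH trans to aryl) | COc1cc(C[C@@]2(O)CO[C@@H](c3cc(OC)c(OCc4ccccc4)c(Br)c3)[C@@H]2O)ccc1OCc1ccccc1 | intermediate
28 | (2S,4R)-2-aryl-4-(arylmethyl)-4-hydroxyoxolan-3-one | COc1cc(C[C@@]2(O)CO[C@@H](c3cc(OC)c(OCc4ccccc4)c(Br)c3)C2=O)ccc1OCc1ccccc1 | intermediate
29 | methyltriphenylphosphonium bromide | C[P+](c1ccccc1)(c1ccccc1)c1ccccc1.[Br-] | starting material
30 | (3S,5S)-5-aryl-3-(arylmethyl)-4-methylideneoxolan-3-ol | COc1cc(C[C@@]2(O)CO[C@@H](c3cc(OC)c(OCc4ccccc4)c(Br)c3)C2=C)ccc1OCc1ccccc1 | intermediate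
31 | B-alkyl-9-BBN adduct of 30 (all-cis) | COc1cc(C[C@@]2(O)CO[C@@H](c3cc(OC)c(OCc4ccccc4)c(Br)c3)[C@H]2CB5C6CCCC5CCC6)ccc1OCc1ccccc1 | intermediate
32 | (3S,4R,5R)-5-[4-(benzyloxy)-3-bromo-5-methoxyphenyl]-3-{[4-(benzyloxy)-3-methoxyphenyl]methyl}-4-(hydroxymethyl)oxolan-3-ol | COc1cc(C[C@@]2(O)CO[C@@H](c3cc(OC)c(OCc4ccccc4)c(Br)c3)[C@H]2CO)ccc1OCc1ccccc1 | intermediate
33 | pinacol boronate of 32 (Bpin in place of Br) | COc1cc(C[C@@]2(O)CO[C@@H](c3cc(OC)c(OCc4ccccc4)c(B5OC(C)(C)C(C)(C)O5)c3)[C@H]2CO)ccc1OCc1ccccc1 | intermediate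
34 | tetra-O-benzyl ether of the target | COc1cc(C[C@@]2(O)CO[C@@H](c3cc(OC)c(OCc7ccccc7)c(-c4cc([C@H]5c6cc(OCc7ccccc7)c(OC)cc6C[C@@](O)(CO)[C@@H]5CO)cc(OC)c4OCc4ccccc4)c3)[C@H]2CO)ccc1OCc1ccccc1 | intermediate
35 | CNP0344108.1 | COc1cc(C[C@@]2(O)CO[C@@H](c3cc(OC)c(O)c(-c4cc([C@H]5c6cc(O)c(OC)cc6C[C@@](O)(CO)[C@@H]5CO)cc(OC)c4O)c3)[C@H]2CO)ccc1O | target

**Step count**
Total step count: 21.
Longest linear sequence: 11 steps (10, 11, 12, 14, 15, 16, 17, 18, 19, 20, 21, from 5-bromovanillin).

**Steps most likely to fail**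

Step 8.
- What may go wrong: telomerisation of 4; polar aldol or Michael consumption of the tin enolate; capture of the aryl radical by the solvent; erosion of the facial selectivity at C3.
- Fallback: known chemistry that makes the two bonds one after the other, setting out from 11 and returning at 15.
- Stille coupling of 11 with tributyl[2-({[tert-butyl(dimethyl)silyl]oxy}methyl)prop-2-en-1-yl]stannane (Pd2(dba)3, P(2-furyl)3, LiCl, DMF) would give the allyl arene F1 (bond C4–C4a).
- Lemieux–Johnson cleavage (OsO4 cat., NaIO4, 2,6-lutidine) would give the keto aldehyde F2.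
- A reversible 6-enolexo intramolecular aldol addition (piperidinium acetate, CH2Cl2) under thermodynamic control should give the hydroxy aldehyde F3 (bond C2–C3), with aryl, CHO and CH2OSi all equatorial and the hydroxyl axial.
- NaBH4 would give the silyl ether diol F4, and Bu4NF would release 15.

Step 20.
- What may go wrong: protodeboronation of the ortho-alkoxy boronate may outrun the slow oxidative addition into the hindered, electron-rich C–Cl bond.
- Fallback: the polarity of the union is reversed, setting out from 15 and returning at 34.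
- The chloride 15 is borylated on its own (B2pin2, Pd2(dba)3, XPhos, KOAc, dioxane) and isolated as the tetralin pinacol boronate F5.
- F5 is then coupled with the bromide 32 (Pd(OAc)2, SPhos, K3PO4, PhMe–H2O), so that the palladium inserts into the weaker C–Br bond.

Step 18.
- What may go wrong: enolisation toward the benzylic C2–H with epimerisation, an α-ketol shift, or retro-aldol opening under the basic ylide.
- Fallback: addition–elimination with a non-basic nucleophile, setting out from 28 and returning at 30.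
- Me3SiCH2MgCl/CeCl3 (THF, −78 °C) should add to the face opposite to the aryl group and give the β-hydroxysilane F6.
- Peterson elimination (KH, THF, 0 °C) then delivers 30.

**Further compounds**
F1 | step 8 | (3S)-3-[4-(benzyloxy)-3-chloro-5-methoxyphenyl]-3-{5-(benzyloxy)-4-methoxy-2-[2-(tert-butyldimethylsilyloxymethyl)prop-2-en-1-yl]phenyl}propanal | COc1cc(cc(Cl)c1OCc1ccccc1)[C@H](CC=O)c1cc(OCc2ccccc2)c(OC)cc1CC(=C)CO[Si](C)(C)C(C)(C)C
F2 | step 8 | keto aldehyde (arylmethyl silyloxymethyl ketone) derived from F1 | COc1cc(cc(Cl)c1OCc1ccccc1)[C@H](CC=O)c1cc(OCc2ccccc2)c(OC)cc1CC(=O)CO[Si](C)(C)C(C)(C)C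
F3 | step 8 | (1S,2R,3S)-1-aryl-3-hydroxy-3-(tert-butyldimethylsilyloxymethyl)tetralin-2-carbaldehyde | COc1cc(cc(Cl)c1OCc1ccccc1)[C@H]1c2cc(OCc3ccccc3)c(OC)cc2C[C@@](O)(CO[Si](C)(C)C(C)(C)C)[C@@H]1C=O
F4 | step 8 | mono-TBS ether of 15 (silyl group on the CH2OH of C3) | COc1cc(cc(Cl)c1OCc1ccccc1)[C@H]1c2cc(OCc3ccccc3)c(OC)cc2C[C@@](O)(CO[Si](C)(C)C(C)(C)C)[C@@H]1CO
F5 | step 20 | pinacol boronate of 15 (Bpin in place of Cl) | COc1cc(cc(B2OC(C)(C)C(C)(C)O2)c1OCc1ccccc1)[C@H]1c2cc(OCc3ccccc3)c(OC)cc2C[C@@](O)(CO)[C@@H]1CO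
F6 | step 18 | 2-aryl-4-(arylmethyl)-3-[(trimethylsilyl)methyl]oxolane-3,4-diol (CH2SiMe3 trans to aryl) | COc1cc(C[C@@]2(O)CO[C@@H](c3cc(OC)c(OCc4ccccc4)c(Br)c3)[C@]2(O)C[Si](C)(C)C)ccc1OCc1ccccc1
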